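**Strategy.** The single stereocentre, C2 of the chroman ring (a tertiary ether carbon carrying CH3, O1 and the octaprenylmethyl chain), is traced back to the carbonyl carbon of all-E-octaprenylacetone, the C43 methyl ketone obtained by cleaving the 2,3-alkene of solanesol. This precursor has eight isolated trisubstituted alkenes and an unbranched CH2CH2 arm at the carbonyl. The key step transfers one CH2, the future C3, enantioselectively to this ketone, forming C2–C3 and an oxirane whose C2–O bond persists as C2–O1 of the pyran ring. A benzylic Grignard reagent then opens the oxirane at C3, and a quinone ketal joins O1 to the arene before reductive aromatisation.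

Key step: step 3

**Remarks before the steps**

- Chroman numbering (O1, C2, C3, C4, C4a, C5 to C8, C8a) is used from the key step onward; C2 is the former ketone carbon and C3 the ylide carbon.
- "The C41 chain" means all-E-octaprenylmethyl, –CH2–[CH2CH=C(CH3)CH2]7–CH2CH=C(CH3)2, i.e. (3E,7E,11E,15E,19E,23E,27E)-4,8,12,16,20,24,28,32-octamethyltritriaconta-3,7,11,15,19,23,27,31-octaenyl.
- Assumption on the chemistry: the (R)-binaphthoxide complex is taken to deliver CH2 to the Si face of an alkyl methyl ketone (O > CH2 > CH3), which gives the R oxirane. If a trial on geranylacetone shows the opposite sense, the (S)-binaphthoxide complex is used and nothing else changes.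

**Step 1**
Reactants: 1 all-E-solanesol
Product: 2 rac-(2R*,3R*)-2,3-epoxysolanesol
Conditions: VO(acac)2 (2 mol%), t-BuOOH (1.2 equiv, anhydrous), toluene, 0 °C to rt
Reagents that add atoms: tert-butyl hydroperoxide, CC(C)(C)OO
Why: Hydroxyl-directed vanadium-catalysed epoxidation: the allylic alkoxide binds the vanadium alkylperoxide and oxygen is delivered only to the 2,3-alkene, the eight remote trisubstituted alkenes having no directing group; the two new centres form as a racemate and are both erased in step 2.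

**Step 2**
Reactants: 2 rac-(2R*,3R*)-2,3-epoxysolanesol
Product: 4 all-E-octaprenylacetone, via solanesol triol 3 (not isolated)
Conditions: H5IO6 (2.5 equiv), THF/H2O 9:1, 0 °C to rt
Reagents that add atoms: water, O
Why: Periodic acid cleavage of an epoxide (Malaprade reaction after in-flask hydrolysis): aqueous H5IO6 opens the trisubstituted oxirane to triol 3 and cleaves both glycol bonds, releasing C1 as formaldehyde and C2 as formic acid and leaving the former C3 as the methyl ketone, while isolated alkenes do not react with periodate.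

**Step 3**
Reactants: 4 all-E-octaprenylacetone; 5 trimethylsulfoxonium iodide
Product: 8 (R)-2-methyl-2-(all-E-octaprenylmethyl)oxirane, via dimethylsulfoxonium methylide 6 (not isolated), via sulfoxonium betaine 7 (not isolated)
Conditions: 5, NaH, THF, reflux, filtration under Ar (ylide 6, 1.2 equiv); then 4, LaLi3(C20H12O2)3 from (R)-1,1'-bi-2-naphthol (5 mol%), (2,4,6-(MeO)3C6H2)3P=O (5 mol%), MS 5 Å, THF, rt
Reagents that add atoms: none
Why: Trivalent lanthanum of the heterobimetallic complex binds the carbonyl oxygen while a lithium binaphthoxide site, tuned by the phosphine oxide, positions the ylide, whose carbon adds to the carbonyl carbon to form C2–C3 and betaine 7. The closest known reaction is the catalytic asymmetric Corey–Chaykovsky epoxidation of methyl ketones with rare-earth alkali-metal binaphthoxide catalysts and an electron-rich triarylphosphine oxide. The oxirane closes by 3-exo-tet displacement of dimethyl sulfoxide from CH2 by the alkoxide, so no bond to C2 is broken after the addition. C2 is set by the catalyst alone: the chiral pocket distinguishes CH3 from the CH2CH2 arm and directs CH2 to the Si face, which corresponds to the R oxirane. The step needs facial selectivity and chemoselectivity; the first is secured by the methyl/unbranched-methylene pair at the carbonyl, the substrate class this catalyst differentiates best, and the second by the eight alkenes being isolated and electron-rich, hence inert to a sulfoxonium ylide. The weakly basic ylide and the neutral medium should leave the E alkenes and the enolisable ketone otherwise untouched.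

**Step 4**
Reactants: 9 1,4-dimethoxy-2,3-dimethylbenzene
Product: 10 1-(chloromethyl)-2,5-dimethoxy-3,4-dimethylbenzene
Conditions: (CH2O)n (1.1 equiv), conc. HCl, HCl (g), 1,4-dioxane, 40 °C
Reagents that add atoms: formaldehyde (from paraformaldehyde), C=O; hydrogen chloride, Cl
Why: Blanc chloromethylation, an electrophilic aromatic substitution at one of the two equivalent free positions of the electron-rich hydroquinone dimethyl ether; near-stoichiometric formaldehyde limits a second substitution.

**Step 5**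
Reactants: 8 (R)-2-methyl-2-(all-E-octaprenylmethyl)oxirane; 10 1-(chloromethyl)-2,5-dimethoxy-3,4-dimethylbenzene
Product: 12 (3R)-1-(2,5-dimethoxy-3,4-dimethylphenyl)-3-methyl tertiary alcohol bearing the C41 chain, via benzylic Grignard reagent 11 (not isolated)
Conditions: 10, Mg, THF, 0 °C, slow addition (11, 2.5 equiv); then 8, CuI (10 mol%), THF, −30 to 0 °C; aq. NH4Cl
Reagents that add atoms: none
Why: Magnesium insertion gives benzylic Grignard reagent 11, and CuI-catalysed SN2 opening of the 2,2-disubstituted oxirane takes place at the unhindered CH2 terminus (the future C3), so the C2–O bond and the configuration set in step 3 are untouched.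

**Step 6**
Reactants: 12 (3R)-tertiary alcohol
Product: 13 2-[(3R)-3-hydroxy-3-methyl-alkyl]-5,6-dimethyl-1,4-benzoquinone bearing the C41 chain
Conditions: (NH4)2Ce(NO3)6 (2.5 equiv), MeCN/CH2Cl2/H2O, 0 °C, 20 min
Reagents that add atoms: water, O
Why: Oxidative demethylation of a hydroquinone dimethyl ether with (NH4)2Ce(NO3)6: two one-electron oxidations with capture of water at the methoxy-bearing carbons and loss of methanol give the para-quinone within minutes at 0 °C, conditions that isolated trisubstituted alkenes and tertiary alcohols in polyprenyl quinone precursors tolerate.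

**Step 7**
Reactants: 13 hydroxyalkyl quinone
Product: 15 (2R)-8a-methoxy-2,7,8-trimethyl-2-(C41 chain)-2,3,4,8a-tetrahydro-6H-chromen-6-one (C8a epimers), via cyclic hemiketal 14 (not isolated)
Conditions: HC(OMe)3, MeOH, CH2Cl2, p-TsOH·H2O (5 mol%), 0 °C to rt; Et3N quench
Reagents that add atoms: methanol, CO
Why: Acid-catalysed intramolecular ketalisation: the tertiary hydroxyl adds 6-exo-trig to the neighbouring quinone carbonyl to give hemiketal 14, whose hydroxyl is exchanged for methoxy through the ring-oxygen-stabilised oxocarbenium ion while the orthoformate removes water; C2–O is never cleaved, so C2 keeps its configuration, and the new ketal centre C8a is flattened again in step 8.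

**Step 8**
Reactants: 15 cyclic quinone monoketal
Product: 17 plastochromanol-8, via methoxy dienol 16 (not isolated)
Conditions: NaBH4, MeOH/THF, 0 °C; then aq. citric acid, 0 °C, under Ar
Reagents that add atoms: none
Why: Reductive aromatisation of a quinone monoketal: hydride adds 1,2 to the cross-conjugated dienone (both β-carbons are fully substituted), and on mild acidification dienol 16 ionises at the ketal carbon with loss of the pseudo-axial methoxy group, whose C–O bond is aligned with the diene π system, and then loses the C6 proton to give the phenol; C2–O1 stays intact throughout, so the R configuration is retained.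

**Compound list**

1 | all-E-solanesol, (2E,6E,10E,14E,18E,22E,26E,30E)-3,7,11,15,19,23,27,31,35-nonamethylhexatriaconta-2,6,10,14,18,22,26,30,34-nonaen-1-ol | CC(C)=CCC/C(C)=C/CC/C(C)=C/CC/C(C)=C/CC/C(C)=C/CC/C(C)=C/CC/C(C)=C/CC/C(C)=C/CC/C(C)=C/CO | starting material
2 | rac-(2R*,3R*)-2,3-epoxysolanesol (trans oxirane, racemate; other eight alkenes all-E) | CC(C)=CCC/C(C)=C/CC/C(C)=C/CC/C(C)=C/CC/C(C)=C/CC/C(C)=C/CC/C(C)=C/CC/C(C)=C/CCC1(C)OC1CO | intermediate
3 | solanesol triol, 2,3-dihydro-2,3-dihydroxysolanesol (stereoisomer mixture) | CC(C)=CCC/C(C)=C/CC/C(C)=C/CC/C(C)=C/CC/C(C)=C/CC/C(C)=C/CC/C(C)=C/CC/C(C)=C/CCC(C)(O)C(O)CO | intermediate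
4 | all-E-octaprenylacetone, (5E,9E,13E,17E,21E,25E,29E)-6,10,14,18,22,26,30,34-octamethylpentatriaconta-5,9,13,17,21,25,29,33-octaen-2-one | CC(C)=CCC/C(C)=C/CC/C(C)=C/CC/C(C)=C/CC/C(C)=C/CC/C(C)=C/CC/C(C)=C/CC/C(C)=C/CCC(C)=O | intermediate
5 | trimethylsulfoxonium iodide | C[S+](C)(C)=O.[I-] | starting material
6 | dimethylsulfoxonium methylide | C[S+](C)(=O)[CH2-] | intermediate
7 | sulfoxonium betaine, (R)-configured tertiary alkoxide carrying CH3, the C41 chain and CH2S(O)(CH3)2 | CC(C)=CCC/C(C)=C/CC/C(C)=C/CC/C(C)=C/CC/C(C)=C/CC/C(C)=C/CC/C(C)=C/CC/C(C)=C/CC[C@]([O-])(C)C[S+](C)(C)=O | intermediate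
8 | (R)-2-methyl-2-(all-E-octaprenylmethyl)oxirane | CC(C)=CCC/C(C)=C/CC/C(C)=C/CC/C(C)=C/CC/C(C)=C/CC/C(C)=C/CC/C(C)=C/CC/C(C)=C/CC[C@]1(C)CO1 | intermediate
9 | 1,4-dimethoxy-2,3-dimethylbenzene | COc1ccc(OC)c(C)c1C | starting material
10 | 1-(chloromethyl)-2,5-dimethoxy-3,4-dimethylbenzene | COc1cc(CCl)c(OC)c(C)c1C | intermediate
11 | benzylic Grignard reagent, 2,5-dimethoxy-3,4-dimethylbenzylmagnesium chloride | COc1cc(C[Mg]Cl)c(OC)c(C)c1C | intermediate
12 | (3R,6E,10E,14E,18E,22E,26E,30E)-1-(2,5-dimethoxy-3,4-dimethylphenyl)-3,7,11,15,19,23,27,31,35-nonamethylhexatriaconta-6,10,14,18,22,26,30,34-octaen-3-ol | CC(C)=CCC/C(C)=C/CC/C(C)=C/CC/C(C)=C/CC/C(C)=C/CC/C(C)=C/CC/C(C)=C/CC/C(C)=C/CC[C@](O)(C)CCc1cc(OC)c(C)c(C)c1OC | intermediate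
13 | 2-[(3R,6E,10E,14E,18E,22E,26E,30E)-3-hydroxy-3,7,11,15,19,23,27,31,35-nonamethylhexatriaconta-6,10,14,18,22,26,30,34-octaenyl]-5,6-dimethyl-1,4-benzoquinone | CC(C)=CCC/C(C)=C/CC/C(C)=C/CC/C(C)=C/CC/C(C)=C/CC/C(C)=C/CC/C(C)=C/CC/C(C)=C/CC[C@](O)(C)CCC1=CC(=O)C(C)=C(C)C1=O | intermediate
14 | cyclic hemiketal, (2R)-8a-hydroxy-2,7,8-trimethyl-2-(C41 chain)-2,3,4,8a-tetrahydro-6H-chromen-6-one (C8a epimers) | CC(C)=CCC/C(C)=C/CC/C(C)=C/CC/C(C)=C/CC/C(C)=C/CC/C(C)=C/CC/C(C)=C/CC/C(C)=C/CC[C@]1(C)CCC2=CC(=O)C(C)=C(C)C2(O)O1 | intermediate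
15 | (2R)-8a-methoxy-2,7,8-trimethyl-2-(C41 chain)-2,3,4,8a-tetrahydro-6H-chromen-6-one (C8a epimers) | CC(C)=CCC/C(C)=C/CC/C(C)=C/CC/C(C)=C/CC/C(C)=C/CC/C(C)=C/CC/C(C)=C/CC/C(C)=C/CC[C@]1(C)CCC2=CC(=O)C(C)=C(C)C2(OC)O1 | intermediate
16 | methoxy dienol, (2R)-8a-methoxy-2,7,8-trimethyl-2-(C41 chain)-3,4,6,8a-tetrahydro-2H-chromen-6-ol (isomer mixture at C6 and C8a) | CC(C)=CCC/C(C)=C/CC/C(C)=C/CC/C(C)=C/CC/C(C)=C/CC/C(C)=C/CC/C(C)=C/CC/C(C)=C/CC[C@]1(C)CCC2=CC(O)C(C)=C(C)C2(OC)O1 | intermediate
17 | plastochromanol-8, (2R)-2,7,8-trimethyl-2-(C41 chain)-3,4-dihydro-2H-chromen-6-ol | CC(C)=CCC/C(C)=C/CC/C(C)=C/CC/C(C)=C/CC/C(C)=C/CC/C(C)=C/CC/C(C)=C/CC/C(C)=C/CC[C@]1(C)CCc2cc(O)c(C)c(C)c2O1 | target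

**Step count**

Total: 8 steps. Longest linear sequence: 7 steps (1, 2, 3, 5, 6, 7, 8 from solanesol); step 4 is the convergent branch.

**Steps most likely to fail**

1. Step 3. Facial discrimination between CH3 and the long CH2CH2 arm may be insufficient, or the catalyst may be slowed by protic traces in the waxy ketone; the oily oxirane cannot be enriched by crystallisation. Fallback, setting out from 1 and 9 and returning at 12: Katsuki–Sharpless asymmetric epoxidation of 1 (Ti(OiPr)4, D-(−)-diethyl tartrate, t-BuOOH, 4 Å sieves, CH2Cl2, −20 °C) should give (2R,3R)-2,3-epoxysolanesol F1. Hydride opening at C2 with NaAlH2(OCH2CH2OCH3)2 in THF at 0 °C gives the (3R)-1,3-diol F2, and selective sulfonylation of the primary hydroxyl (TsCl, pyridine, 0 °C) gives the (3R)-3-hydroxy primary tosylate F3. In parallel, 9 is brominated (NBS, MeCN) to 1-bromo-2,5-dimethoxy-3,4-dimethylbenzene F4 and converted with Mg in THF into 2,5-dimethoxy-3,4-dimethylphenylmagnesium bromide F5. Li2CuCl4-catalysed coupling of excess F5 with F3 at low temperature gives 12. Here C1 and C2 of solanesol become C4 and C3 of the chroman, and the stereocentre is set by the reagent-controlled epoxidation.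

2. Step 8. The mixed ketal may ionise with loss of the ring oxygen instead of methoxide (giving a ring-opened hydroquinone monomethyl ether), or hydride addition may be incomplete. Fallback, setting out from 13 and returning at 17: reduction of 13 with aqueous Na2S2O4 in Et2O gives the hydroquinone tertiary alcohol F6. Acid-catalysed cyclodehydration (catalytic p-TsOH, toluene, 50 °C, Ar) closes the ring at the hydroquinone oxidation level through a hemiketal of the keto tautomer and loss of water from the ring carbon, a pathway that should keep C2–O intact and proceed mainly with retention.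

3. Step 5. Wurtz homocoupling may consume the benzylic chloride during magnesium insertion, and magnesium halide may promote Meinwald rearrangement or halohydrin formation of the 2,2-disubstituted oxirane before C–C bond formation. Fallback, setting out from 10 and 8 and returning at 12: displacement of chloride in 10 with PhSO2Na (DMF, 60 °C) gives 2,5-dimethoxy-3,4-dimethylbenzyl phenyl sulfone F7. Its lithio derivative (n-BuLi, THF/DMPU, −78 °C to rt) opens 8 at CH2 to give the γ-hydroxy sulfone F8 (epimers at the sulfonyl carbon). Reductive desulfonylation with sodium amalgam (Na/Hg, Na2HPO4, MeOH/THF, −20 °C) gives 12.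

**Further compounds**

F1 | step 3 | (2R,3R)-2,3-epoxysolanesol | CC(C)=CCC/C(C)=C/CC/C(C)=C/CC/C(C)=C/CC/C(C)=C/CC/C(C)=C/CC/C(C)=C/CC/C(C)=C/CC[C@@]1(C)O[C@@H]1CO
F2 | step 3 | (3R,6E,10E,14E,18E,22E,26E,30E)-3,7,11,15,19,23,27,31,35-nonamethylhexatriaconta-6,10,14,18,22,26,30,34-octaene-1,3-diol | CC(C)=CCC/C(C)=C/CC/C(C)=C/CC/C(C)=C/CC/C(C)=C/CC/C(C)=C/CC/C(C)=C/CC/C(C)=C/CC[C@](O)(C)CCO
F3 | step 3 | (3R)-3-hydroxy primary 4-methylbenzenesulfonate of diol F2 | CC(C)=CCC/C(C)=C/CC/C(C)=C/CC/C(C)=C/CC/C(C)=C/CC/C(C)=C/CC/C(C)=C/CC/C(C)=C/CC[C@](O)(C)CCOS(=O)(=O)c1ccc(C)cc1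
F4 | step 3 | 1-bromo-2,5-dimethoxy-3,4-dimethylbenzene | COc1cc(Br)c(OC)c(C)c1C
F5 | step 3 | 2,5-dimethoxy-3,4-dimethylphenylmagnesium bromide | COc1cc([Mg]Br)c(OC)c(C)c1C
F6 | step 8 | 5-[(3R)-3-hydroxy-3-methyl-alkyl bearing the C41 chain]-2,3-dimethylbenzene-1,4-diol | CC(C)=CCC/C(C)=C/CC/C(C)=C/CC/C(C)=C/CC/C(C)=C/CC/C(C)=C/CC/C(C)=C/CC/C(C)=C/CC[C@](O)(C)CCc1cc(O)c(C)c(C)c1O
F7 | step 5 | 2,5-dimethoxy-3,4-dimethylbenzyl phenyl sulfone | COc1cc(CS(=O)(=O)c2ccccc2)c(OC)c(C)c1C
F8 | step 5 | γ-hydroxy sulfone, 1-phenylsulfonyl derivative of 12 (epimers at the sulfonyl carbon) | CC(C)=CCC/C(C)=C/CC/C(C)=C/CC/C(C)=C/CC/C(C)=C/CC/C(C)=C/CC/C(C)=C/CC/C(C)=C/CC[C@](O)(C)CC(c1cc(OC)c(C)c(C)c1OC)S(=O)(=O)c1ccccc1
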